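## The problem

Mollicellin A (22) is an achiral depsidone with four rings. Ring A is a pentasubstituted benzene (A-C1 lactone carbonyl, A-C2 ether oxygen, A-C3 CHO, A-C4 OH, A-C6 CH3). Ring B is the benzene ring of a 2,2,5-trimethylchroman-4-one. The two arenes are joined twice, by an ether oxygen between A-C2 and B-C6 and by an ester from A-C1 to the oxygen on B-C7, which encloses a seven-membered dioxepinone. There is no stereocentre, so the whole difficulty is regiochemical. The oxygen at B-C6 lies between the C5 methyl group and the C7 oxygen, and the carbonyl at A-C1 lies between the ether oxygen and the A-C6 methyl group; an electrophile would choose neither position unaided. The diaryl ether carries four ortho substituents and is therefore hard to form. Three groups limit the reagents: the salicylaldehyde, the aryl ester of the lactone (opened by alkoxide or hydroxide), and the enolisable chromanone (retro-oxa-Michael opening under strong base). The feature that opens the route is that the lactone carbonyl is bonded to A-C1 and to the B-C7 oxygen, and both A-C1 and B-C7 are ortho to the ether bridge. A carbonyl carried on the B-C7 oxygen as a carbonate therefore sits seven atoms from a carbanion at A-C1 and can be handed over to it, so ring A needs no carboxyl group while it is assembled.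

## Retrosynthesis

22 is taken back to 21, in which the aldehyde is a 1,3-dioxolane and the A-C4 hydroxyl a methoxymethyl ether. One mild acid treatment removes both, and the lactone and chromanone tolerate it.

In 21 the bond from A-C1 to the lactone carbonyl is cut. This gives aryllithium 20 and, before it, iodide 19, whose B-C7 oxygen carries a phenyl carbonate. The neighbouring cuts are weaker. Cutting the ester C–O bond requires a carboxyl on ring A throughout. Cutting the ether C–O bond last means an intramolecular copper coupling to a tetra-ortho-substituted ether inside a seven-membered ring. The chosen cut leaves an acyl transfer for the ring closure, and the carbonyl carbon comes from phenyl chloroformate 17. The forward step needs iodine–lithium exchange to be faster than any addition of the reagent, and the aryllithium to find its own carbonate first. The ring-B ketone is left free in 19. It is a vinylogous ester hindered by the peri methyl group, so its acetal would be strained and would not form under conditions the methoxymethyl ether tolerates. The aryllithium cannot reach it within the molecule.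

19 comes from aldehyde 18 by acetalisation, 18 from phenol 16 and 17, and 16 from 4-methoxybenzyl ether 15. The order is deliberate. The benzyl-type ether is removed oxidatively before the electron-rich benzylic acetal exists, and the acetal is made last under aprotic conditions so the carbonate is not transesterified. A temporary group on the B-C7 oxygen is unavoidable, because a carbonate would not survive the ether-forming step.

In 15 the A-C2–O bond is cut, giving phenol 9 and fluoroarene 14 (nucleophilic aromatic substitution of a fluoride ortho to the formyl group). Coupling 9 with the symmetrical 10 would be sterically easier. Iodine would then have to be introduced on the diaryl ether, where A-C5 (para to the aryloxy group) and B-C8 compete and A-C1 lies under ring B. Placing iodine before the coupling fixes its position, at the cost of displacing a fluoride flanked by CHO and I with a hindered phenoxide. The C–I bond is meta to the aldehyde and is not activated.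

14 is taken back through iodophenol 13 and phenol 12 to the symmetrical 2,6-difluoro-4-methylbenzaldehyde 10. One fluorine is exchanged for hydroxyl (the phenoxide formed prevents a second exchange), iodine enters para to that hydroxyl, and the phenol is capped.

9 comes from catechol 8 by alkylation of the more acidic 7-OH. In 8 the C4–C4a and O1–C2 bonds are cut, giving triol 5 and 3-methylbut-2-enoic acid 6 (acylation and oxa-Michael closure in one operation).

The B-C6 oxygen of 5 is traced to the formyl group of 3, and 3 to orcinol 1. Positions 4 and 6 of 1 are equivalent: one takes the formyl group that becomes the oxygen, the other later takes the acyl group. Oxygenating a preformed 7-hydroxychromanone would be expected to occur at C8 instead.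

## Roads not taken

Alternative 1: The ester C–O bond and the A-C1–A-C6 bond are cut together, so ring A is built on the ring-B oxygen. Heating dioxinone A3 with bromophenol A2 releases an acylketene that acylates the phenol to give triketo ester A4. Base then acid folds A4 by a C2-to-C7 aldol condensation into depside A1. The merits are real: ring A and the ester arise in one operation under neutral conditions, the orsellinate pattern forms by itself, and no organolithium is needed. For the construction of ring A it is shorter than steps 5 to 7 of the chosen plan. Its weak points lie elsewhere: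
- A1 has no ether bridge, so the seven-membered ring must be closed by an intramolecular copper coupling to a tetra-ortho-substituted ether.
- A1 has no formyl group, and late formylation must choose A-C3 over A-C5.
- A2 needs bromine at C6 between methyl and hydroxyl, where bromination of a 7-hydroxychromanone is expected at C8.
- A4 can also fold to pyrones.

Against the elegance of the fold, the chosen plan carries the aldehyde from the first ring-A intermediate, makes the hindered ether intermolecularly, and leaves only an acyl transfer for the ring closure.

Alternative 2: The C4–C3 and O1–C2 bonds of the pyran ring are cut. Salicylaldehyde A6 (the 4-O-benzyl ether of 3) is converted by Sc(OSO2CF3)3 and a methyl orthoester into an O-methyl ortho-quinone methide, which alkene A7 captures in a [4+2] cycloaddition to give chromane A5. The regiochemistry of the annulation is fixed by the aldehyde, and the step is catalytic. In this respect it is better than step 3 of the chosen plan, where the arene must choose the acylation site. For 22 it falls short in three ways: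
- A5 is at the ether oxidation level at C4 and must be oxidised to the ketone.
- The formyl group that the chosen plan turns into the C6 oxygen is consumed as C4, so C6 must be hydroxylated afterwards against the C8 preference.
- The depsidone core is not addressed; the new stereocentre is irrelevant.

The chosen plan accepts a less certain annulation because one operation on 3 then places the C6 oxygen correctly.

Alternative 3: The A-C1–A-C6 and A-C3–A-C4 bonds are cut, and ring A is annulated onto dioxepinone A9, which already holds both C–O bonds of the central ring. The lithium dienolate of A9 adds through its alpha-carbon to crotonate A10 (Michael addition), and the gamma-carbon then condenses with the ester (Claisen condensation) to give cyclohexenone A8. This avoids the tetra-ortho-substituted diaryl ether altogether, since the ether bond is made as an enol ether, and it needs no halogen. In this it is superior to step 8 of the chosen plan. Its weak points: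
- The dienolate and the released methoxide act beside an aryl ester lactone, which they can open.
- Alpha-versus-gamma selectivity in the Michael step is uncertain.
- A8 must still be dehydrogenated to the phenol and formylated at A-C3, with the fragile lactone present.

The chosen plan has the harder ether formation, but it ends one step after the ring closure with the aldehyde already in place.

Key step: step 12

Remark on the chemistry: mollicellin A has no stereocentre, so no step controls configuration and the SMILES of the route carry no stereodescriptors.

## Route

Step 1
Reactants: 1 orcinol (5-methylbenzene-1,3-diol)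
Product: 3 2,4-dihydroxy-6-methylbenzaldehyde (orcylaldehyde), via aryliminium chloride 2 (not isolated)
Conditions: POCl3, DMF, 0 °C → rt; then H2O, 50 °C
Reagents that add atoms: N,N-dimethylformamide (formyl carbon), CN(C)C=O; water (aldehyde oxygen), O
Why: Vilsmeier–Haack formylation: the chloroiminium ion attacks orcinol para to one hydroxyl and ortho to the other (C4, equivalent to C6), the usual site for this phenol, and water hydrolyses iminium salt 2.

Step 2
Reactants: 3 2,4-dihydroxy-6-methylbenzaldehyde
Product: 5 6-methylbenzene-1,2,4-triol, via aryl formate 4 (not isolated)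
Conditions: H2O2 (30% aq.), NaOH (1 M aq.), 0 °C → rt, argon; then dilute HCl
Reagents that add atoms: hydrogen peroxide, OO
Why: Dakin oxidation: hydroperoxide adds to the aldehyde of the ortho- and para-hydroxylated ring, aryl migration gives formate 4, and the base hydrolyses it; air is excluded because the hydroxyquinol oxidises easily, and the crude triol is used at once.

Step 3
Reactants: 5 6-methylbenzene-1,2,4-triol; 6 3-methylbut-2-enoic acid
Product: 8 6,7-dihydroxy-2,2,5-trimethylchroman-4-one, via aryl enone 7 (not isolated)
Conditions: P2O5 in MeSO3H (Eaton's reagent), 70 °C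
Reagents that add atoms: none
Why: Friedel–Crafts acylation followed by oxa-Michael closure, the standard one-pot route from phenols to 2,2-dimethylchroman-4-ones; acylation is expected para to the C2 hydroxyl and beside the methyl group rather than between two oxygens, as hydroxyquinol and orcinol behave, and only the C4 hydroxyl is ortho to the new acyl group and can close the ring.

Step 4
Reactants: 8 6,7-dihydroxy-2,2,5-trimethylchroman-4-one
Product: 9 6-hydroxy-7-[(4-methoxybenzyl)oxy]-2,2,5-trimethylchroman-4-one
Conditions: 4-MeOC6H4CH2Cl (1.05 equiv), K2CO3 (1.1 equiv), DMF, 40 °C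
Reagents that add atoms: 4-methoxybenzyl chloride, COc1ccc(CCl)cc1
Why: Williamson ether synthesis: the 7-OH is para to the ketone (a vinylogous acid) and unhindered, so one equivalent of weak base ionises and alkylates it, while the 6-OH between methyl and oxygen stays free, as in the 4-O-alkylation of 3,4-dihydroxyaryl ketones.

Step 5
Reactants: 10 2,6-difluoro-4-methylbenzaldehyde
Product: 12 2-fluoro-6-hydroxy-4-methylbenzaldehyde, via sulfonylethyl ether 11 (not isolated)
Conditions: MeSO2CH2CH2OH (1.5 equiv), NaH (3 equiv), DMF, 0 °C → rt; then dilute HCl
Reagents that add atoms: 2-(methylsulfonyl)ethanol (its oxygen), CS(=O)(=O)CCO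
Why: Nucleophilic aromatic substitution of a fluoride ortho to the aldehyde by the alkoxide, then E1cB loss of methyl vinyl sulfone from ether 11, a known hydroxide surrogate for activated aryl fluorides; the two fluorines are equivalent and the phenoxide formed blocks a second substitution.

Step 6
Reactants: 12 2-fluoro-6-hydroxy-4-methylbenzaldehyde
Product: 13 2-fluoro-6-hydroxy-3-iodo-4-methylbenzaldehyde
Conditions: N-iodosuccinimide (1.05 equiv), CF3CO2H (0.3 equiv), MeCN, 0 °C → rt
Reagents that add atoms: N-iodosuccinimide, O=C1CCC(=O)N1I
Why: Electrophilic aromatic iodination: the chelated phenol directs para, as salicylaldehydes and 3-fluorophenols do, and the para position is the one between fluorine and methyl; doing this on the small phenol lets any ortho isomer be removed before the fragments are joined.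

Step 7
Reactants: 13 2-fluoro-6-hydroxy-3-iodo-4-methylbenzaldehyde
Product: 14 2-fluoro-3-iodo-6-(methoxymethoxy)-4-methylbenzaldehyde
Conditions: MeOCH2Cl, i-Pr2NEt, CH2Cl2, 0 °C → rt
Reagents that add atoms: chloromethyl methyl ether, COCCl
Why: Methoxymethyl ether formation on the phenol; the ether removes the phenoxide that would deactivate the ring in step 8, is stable to base and to butyllithium, and falls in the final acid step.

Step 8
Reactants: 9 6-hydroxy-7-[(4-methoxybenzyl)oxy]-2,2,5-trimethylchroman-4-one; 14 2-fluoro-3-iodo-6-(methoxymethoxy)-4-methylbenzaldehyde
Product: 15 3-iodo-6-(methoxymethoxy)-2-({7-[(4-methoxybenzyl)oxy]-2,2,5-trimethyl-4-oxochroman-6-yl}oxy)-4-methylbenzaldehyde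
Conditions: Cs2CO3, DMSO, 100 °C
Reagents that add atoms: none
Why: Nucleophilic aromatic substitution: the 6-phenoxide of 9 (para to the ring oxygen and not conjugated with the ketone, hence nucleophilic) displaces the only fluoride, which is ortho to the aldehyde; the iodide is meta to the aldehyde and is not displaced.

Step 9
Reactants: 15 the diaryl ether of step 8
Product: 16 2-[(7-hydroxy-2,2,5-trimethyl-4-oxochroman-6-yl)oxy]-3-iodo-6-(methoxymethoxy)-4-methylbenzaldehyde
Conditions: DDQ (1.5 equiv), CH2Cl2–pH 7 phosphate buffer (10:1), rt
Reagents that add atoms: none
Why: Oxidative cleavage of the 4-methoxybenzyl ether (hydride abstraction by DDQ, then hydrolysis of the oxocarbenium ion); the aryl iodide, methoxymethyl ether, aldehyde and ketone are inert under the buffered conditions.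

Step 10
Reactants: 16 the phenol of step 9; 17 phenyl chloroformate
Product: 18 6-[2-formyl-6-iodo-3-(methoxymethoxy)-5-methylphenoxy]-2,2,5-trimethyl-4-oxochroman-7-yl phenyl carbonate
Conditions: pyridine, CH2Cl2, 0 °C
Reagents that add atoms: none
Why: O-acylation of the only free phenol by a chloroformate gives the mixed diaryl carbonate, which places the future lactone carbonyl on the B-C7 oxygen.

Step 11
Reactants: 18 the carbonate aldehyde of step 10
Product: 19 6-[2-(1,3-dioxolan-2-yl)-6-iodo-3-(methoxymethoxy)-5-methylphenoxy]-2,2,5-trimethyl-4-oxochroman-7-yl phenyl carbonate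
Conditions: (Me3SiOCH2)2 (1.5 equiv), Me3SiOSO2CF3 (5 mol %), CH2Cl2, −78 → −40 °C; pyridine quench
Reagents that add atoms: 1,2-bis(trimethylsilyloxy)ethane, C[Si](C)(C)OCCO[Si](C)(C)C
Why: Noyori acetalisation: the conditions are aprotic, so the carbonate is not transesterified, and cold enough to spare the methoxymethyl ether; the aldehyde reacts far faster than the peri-hindered vinylogous-ester ketone, which stays free.

Step 12
Reactants: 19 the iodo carbonate of step 11
Product: 21 protected mollicellin A (22 with the A-C3 formyl group as 1,3-dioxolane and the A-C4 hydroxyl as methoxymethyl ether), via aryllithium 20 (not isolated)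
Conditions: n-BuLi (1.0 equiv, slow addition), THF–Et2O (0.01 M), −100 °C, then −78 → 0 °C; aq. NH4Cl
Reagents that add atoms: none
Why: Parham cyclisation: n-butyllithium exchanges the iodine at A-C1 for lithium, aryllithium 20 adds to the carbonate carbonyl held on the B-C7 oxygen, and the tetrahedral alkoxide expels an aryloxide. The ring closes in a 7-exo-trig mode, helped by coordination of lithium to the carbonate oxygen across the ortho,ortho' ether tether. If phenoxide leaves, 21 forms directly; if the ring-B phenoxide leaves, the phenyl ester formed is an activated ester that the same phenoxide should close again on warming to 0 °C, so both paths lead to 21. The closest known reactions are Parham cycloacylations of aryllithiums onto tethered esters, carbamates and carbonates, and anionic Fries shifts started by halogen–lithium exchange. No stereocentre is formed. Exchange must be faster than butyl addition to the carbonate or the ketone: aryl iodides exchange with n-butyllithium faster than the reagent adds even to ketones, one equivalent is added slowly at −100 °C, and the ketone is a hindered vinylogous ester. The aryllithium must also acylate within its own molecule before meeting another: high dilution and the short tether favour this, and its own ketone is out of reach because a bond to it would bridge meta positions of ring B. The dioxolane and the methoxymethyl ether do not react with the reagent.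

Step 13
Reactants: 21 protected mollicellin A
Product: 22 mollicellin A
Conditions: CF3CO2H–CH2Cl2 (1:4), H2O (10 equiv), 0 °C → rt
Reagents that add atoms: water (aldehyde oxygen), O
Why: Acid hydrolysis of the dioxolane and acid cleavage of the methoxymethyl ether in one operation; the medium is non-nucleophilic, so the aryl ester of the lactone and the chromanone should survive.

## Compound list

1 | orcinol (5-methylbenzene-1,3-diol) | Cc1cc(O)cc(O)c1 | starting material
2 | [(2,4-dihydroxy-6-methylphenyl)methylidene]dimethyliminium chloride | Cc1cc(O)cc(O)c1C=[N+](C)C.[Cl-] | intermediate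
3 | 2,4-dihydroxy-6-methylbenzaldehyde (orcylaldehyde) | Cc1cc(O)cc(O)c1C=O | intermediate
4 | 2,4-dihydroxy-6-methylphenyl formate | Cc1cc(O)cc(O)c1OC=O | intermediate
5 | 6-methylbenzene-1,2,4-triol | Cc1cc(O)cc(O)c1O | intermediate
6 | 3-methylbut-2-enoic acid | CC(C)=CC(=O)O | starting material
7 | 3-methyl-1-(2,4,5-trihydroxy-6-methylphenyl)but-2-en-1-one | CC(C)=CC(=O)c1c(C)c(O)c(O)cc1O | intermediate
8 | 6,7-dihydroxy-2,2,5-trimethylchroman-4-one | CC1(C)CC(=O)c2c(C)c(O)c(O)cc2O1 | intermediate
9 | 6-hydroxy-7-[(4-methoxybenzyl)oxy]-2,2,5-trimethylchroman-4-one | COc1ccc(COc2cc3c(c(C)c2O)C(=O)CC(C)(C)O3)cc1 | intermediate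
10 | 2,6-difluoro-4-methylbenzaldehyde | Cc1cc(F)c(C=O)c(F)c1 | starting material
11 | 2-fluoro-4-methyl-6-[2-(methylsulfonyl)ethoxy]benzaldehyde | Cc1cc(F)c(C=O)c(OCCS(C)(=O)=O)c1 | intermediate
12 | 2-fluoro-6-hydroxy-4-methylbenzaldehyde | Cc1cc(O)c(C=O)c(F)c1 | intermediate
13 | 2-fluoro-6-hydroxy-3-iodo-4-methylbenzaldehyde | Cc1cc(O)c(C=O)c(F)c1I | intermediate
14 | 2-fluoro-3-iodo-6-(methoxymethoxy)-4-methylbenzaldehyde | COCOc1cc(C)c(I)c(F)c1C=O | intermediate
15 | 3-iodo-6-(methoxymethoxy)-2-({7-[(4-methoxybenzyl)oxy]-2,2,5-trimethyl-4-oxochroman-6-yl}oxy)-4-methylbenzaldehyde | Cc1cc(OCOC)c(C=O)c(Oc2c(C)c3c(cc2OCc2ccc(OC)cc2)OC(C)(C)CC3=O)c1I | intermediate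
16 | 2-[(7-hydroxy-2,2,5-trimethyl-4-oxochroman-6-yl)oxy]-3-iodo-6-(methoxymethoxy)-4-methylbenzaldehyde | Cc1cc(OCOC)c(C=O)c(Oc2c(C)c3c(cc2O)OC(C)(C)CC3=O)c1I | intermediate
17 | phenyl chloroformate | O=C(Cl)Oc1ccccc1 | starting material
18 | 6-[2-formyl-6-iodo-3-(methoxymethoxy)-5-methylphenoxy]-2,2,5-trimethyl-4-oxochroman-7-yl phenyl carbonate | Cc1cc(OCOC)c(C=O)c(Oc2c(C)c3c(cc2OC(=O)Oc2ccccc2)OC(C)(C)CC3=O)c1I | intermediate
19 | 6-[2-(1,3-dioxolan-2-yl)-6-iodo-3-(methoxymethoxy)-5-methylphenoxy]-2,2,5-trimethyl-4-oxochroman-7-yl phenyl carbonate | Cc1cc(OCOC)c(C2OCCO2)c(Oc2c(C)c3c(cc2OC(=O)Oc2ccccc2)OC(C)(C)CC3=O)c1I | intermediate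
20 | aryllithium of 19 (lithium in place of iodine at A-C1) | [Li]c1c(C)cc(OCOC)c(C2OCCO2)c1Oc1c(C)c2c(cc1OC(=O)Oc1ccccc1)OC(C)(C)CC2=O | intermediate
21 | protected mollicellin A (A-C3 formyl as 1,3-dioxolane, A-C4 hydroxyl as methoxymethyl ether, ring-B ketone free) | Cc1cc(OCOC)c(C2OCCO2)c2c1C(=O)Oc1cc3c(c(C)c1O2)C(=O)CC(C)(C)O3 | intermediate
22 | mollicellin A | Cc1cc(O)c(C=O)c2c1C(=O)Oc1cc3c(c(C)c1O2)C(=O)CC(C)(C)O3 | target

## Step count and least certain steps

Total: 13 steps. Longest linear sequence: 10 steps (steps 1 to 4 and 8 to 13, from orcinol). The ring-A branch (steps 5 to 7) is three steps and joins at step 8.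

Step 12 (key step). Three processes could spoil it: butyl addition to the carbonate, or enolisation of the ketone, before exchange; proton transfer from the ketone alpha-position of a second molecule to the aryllithium; and incomplete re-closure of the phenyl ester and ring-B phenoxide pair, because that phenoxide is the better leaving group. The last would leave ring-opened material after work-up. Fallback: a carbonylative closure that forms the same bond without a carbanion, setting out from 16. Under CO (1 atm) with Pd(OAc)2, Xantphos and Et3N in toluene at 90 °C, zerovalent palladium inserts into the C–I bond, CO insertion gives the acylpalladium species, and the ring-B phenol captures it to give O-(methoxymethyl)mollicellin A F1. CF3CO2H in CH2Cl2 then removes the methoxymethyl group and the route is rejoined at 22.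

Step 8. The fluoride is flanked by CHO and I and the phenoxide by methyl and benzyloxy, so substitution may be slow. Prolonged heating with base could then allow aldol condensation between the chromanone C3 position and the aldehyde, or retro-oxa-Michael opening of the pyranone. Fallback: couple before iodination, setting out from 9 and 10. Cs2CO3 in DMF at 60 °C should give the unhindered fluoro diaryl ether F2. KOH in DMSO–H2O exchanges the remaining fluoride for hydroxyl to give salicylaldehyde F3. N-iodosuccinimide with CF3CO2H gives iodophenol F4, and MeOCH2Cl with i-Pr2NEt rejoins the route at 15. This trades the steric problem for a regiochemical one: iodination must then choose A-C1 over A-C5 on the diaryl ether itself.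

Step 3. Acylation may occur between the two oxygens (C3 of the triol) instead of beside the methyl group, and the triol may oxidise to the hydroxyquinone before it reacts. Fallback: fix the acyl position first and add the oxygen second, setting out from 1. Acetylation of 1 (AcOH, BF3·OEt2) gives 1-(2,4-dihydroxy-6-methylphenyl)ethanone F5. Elbs persulfate oxidation (K2S2O8, aq. KOH), which attacks para to the chelated hydroxyl, gives the aryl sulfate F6. Acid hydrolysis of F6 gives 1-(2,4,5-trihydroxy-6-methylphenyl)ethanone F7. Kabbe condensation of F7 with acetone and pyrrolidine under argon closes the pyranone and rejoins the route at 8.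

Step 6. Iodination may go ortho to the hydroxyl (between OH and methyl) in competition with para, because the para position is also ortho to fluorine; a second iodination is possible too. Fallback: iodinate while the ring is still symmetrical, setting out from 10. N-iodosuccinimide in CF3SO3H should give 2,6-difluoro-3-iodo-4-methylbenzaldehyde F8 as the only possible isomer. The reagent of step 5 is then expected to attack the fluoride remote from iodine on steric grounds, giving the sulfonylethyl ether F9. F9 loses methyl vinyl sulfone in the same flask and the route is rejoined at 13.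

## Further compounds

F1 | step 12 | O-(methoxymethyl)mollicellin A (22 with the A-C4 hydroxyl as methoxymethyl ether, aldehyde free) | Cc1cc(OCOC)c(C=O)c2c1C(=O)Oc1cc3c(c(C)c1O2)C(=O)CC(C)(C)O3
F2 | step 8 | 2-fluoro-6-({7-[(4-methoxybenzyl)oxy]-2,2,5-trimethyl-4-oxochroman-6-yl}oxy)-4-methylbenzaldehyde | Cc1cc(F)c(C=O)c(Oc2c(C)c3c(cc2OCc2ccc(OC)cc2)OC(C)(C)CC3=O)c1
F3 | step 8 | 2-hydroxy-6-({7-[(4-methoxybenzyl)oxy]-2,2,5-trimethyl-4-oxochroman-6-yl}oxy)-4-methylbenzaldehyde | Cc1cc(O)c(C=O)c(Oc2c(C)c3c(cc2OCc2ccc(OC)cc2)OC(C)(C)CC3=O)c1
F4 | step 8 | 6-hydroxy-3-iodo-2-({7-[(4-methoxybenzyl)oxy]-2,2,5-trimethyl-4-oxochroman-6-yl}oxy)-4-methylbenzaldehyde | Cc1cc(O)c(C=O)c(Oc2c(C)c3c(cc2OCc2ccc(OC)cc2)OC(C)(C)CC3=O)c1I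
F5 | step 3 | 1-(2,4-dihydroxy-6-methylphenyl)ethanone | CC(=O)c1c(C)cc(O)cc1O
F6 | step 3 | potassium 3-acetyl-4,6-dihydroxy-2-methylphenyl sulfate | CC(=O)c1c(C)c(OS(=O)(=O)[O-])c(O)cc1O.[K+]
F7 | step 3 | 1-(2,4,5-trihydroxy-6-methylphenyl)ethanone | CC(=O)c1c(C)c(O)c(O)cc1O
F8 | step 6 | 2,6-difluoro-3-iodo-4-methylbenzaldehyde | Cc1cc(F)c(C=O)c(F)c1I
F9 | step 6 | 2-fluoro-3-iodo-4-methyl-6-[2-(methylsulfonyl)ethoxy]benzaldehyde | Cc1cc(OCCS(C)(=O)=O)c(C=O)c(F)c1I
A1 | alternative 1 | 6-bromo-2,2,5-trimethyl-4-oxochroman-7-yl 2,4-dihydroxy-6-methylbenzoate (bromo depside) | Cc1cc(O)cc(O)c1C(=O)Oc1cc2OC(C)(C)CC(=O)c2c(C)c1Br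
A2 | alternative 1 | 6-bromo-7-hydroxy-2,2,5-trimethylchroman-4-one | CC1(C)CC(=O)c2c(C)c(Br)c(O)cc2O1
A3 | alternative 1 | 6-(2,4-dioxopentyl)-2,2-dimethyl-4H-1,3-dioxin-4-one | CC(=O)CC(=O)CC1=CC(=O)OC(C)(C)O1
A4 | alternative 1 | 6-bromo-2,2,5-trimethyl-4-oxochroman-7-yl 3,5,7-trioxooctanoate | CC(=O)CC(=O)CC(=O)CC(=O)Oc1cc2OC(C)(C)CC(=O)c2c(C)c1Br
A5 | alternative 2 | 7-(benzyloxy)-4-methoxy-2,2,5-trimethylchromane (racemic, one enantiomer drawn) | CO[C@H]1CC(C)(C)Oc2cc(OCc3ccccc3)cc(C)c21
A6 | alternative 2 | 4-(benzyloxy)-2-hydroxy-6-methylbenzaldehyde | Cc1cc(OCc2ccccc2)cc(O)c1C=O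
A7 | alternative 2 | 2-methylpropene | CC(C)=C
A8 | alternative 3 | tetrahydro depsidone with ring A as a 6-methylcyclohexenone, ketone at A-C4, ring-B ketone as dioxolane (racemic, one enantiomer drawn) | C[C@H]1CC(=O)CC2=C1C(=O)Oc1cc3OC(C)(C)CC4(OCCO4)c3c(C)c1O2
A9 | alternative 3 | ring-B-fused 3-methyl-1,4-dioxepin-5-one (enol ether lactone with methyl on the A-C2 carbon, ring-B ketone as dioxolane) | CC1=CC(=O)Oc2cc3OC(C)(C)CC4(OCCO4)c3c(C)c2O1
A10 | alternative 3 | methyl (E)-but-2-enoate | C/C=C/C(=O)OC
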